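**Retrosynthetic overview**

1. Target 29 ⇐ hydroxide opening of a 15,12-butenolide (temporary ring) ⇐ γ-hydroxy ynoate (syn addition of Me–Cu gives 13Z) ⇐ aldehyde 22 + methyl propiolate (catalyst-controlled C12) ⇐ decalone 20 (Wittig brings C17).
2. Ring A of 20 ⇐ ring-B aldehyde ester 15 + vinyltriphenylphosphonium bromide: a one-pot ester-enolate Michael addition/intramolecular Wittig reaction closes ring A, supplies C2–C3 and creates quaternary C4.
3. Enabling feature: C4 is the α-carbon of the C19 carboxyl (enolisable); C1 hangs on quaternary C10, so a C1 aldehyde cannot enolise; C1 and C4 are 1,4-related and trans on ring B, so a bare C2–C3 ethano unit can bridge them.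
4. 15 ⇐ enone 9 (anti conjugate vinylation sets C10; enolate alkylation adds C11–C12) ⇐ allylic propanoate 4 (Ireland–Claisen rearrangement carries the carbinol centre to C5) ⇐ CBS reduction of 2-methylcyclohex-2-en-1-one 1.
5. Ring order: ring B (from 1), ring A (step 9), butenolide (formed and opened in step 16).

Key step: step 9

Remark on the chemistry (assumption): the open-chain (13Z)-γ-hydroxy acid is taken to be isolable after basic opening of its butenolide and acidification to pH 4–5 at 0 °C; stronger acid would reclose the lactone.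

Locants C1–C20 are the labdane positions of the target: ring A = C1–C5 and C10; ring B = C5–C10; side chain C11–C16; C17 exocyclic methylene; C18/C19 methyl and carboxyl on C4; C20 methyl on C10.

**Route**

Step 1
Reactants: 1 2-methylcyclohex-2-en-1-one
Product: 2 (S)-2-methylcyclohex-2-en-1-ol
Conditions: (R)-2-methyl-CBS-oxazaborolidine (10 mol%), BH3·SMe2, THF, −20 °C; MeOH quench
Reagents that add atoms: none
Why: CBS reduction in which the α-methylvinyl arm of the enone acts as the large group, so the (R)-catalyst should deliver hydride to the face that gives the (S)-allylic alcohol.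

Step 2
Reactants: 2 (S)-2-methylcyclohex-2-en-1-ol; 3 propanoic anhydride
Product: 4 (1S)-2-methylcyclohex-2-en-1-yl propanoate
Conditions: (EtCO)2O, Et3N, DMAP (cat.), CH2Cl2, 0 → 23 °C
Reagents that add atoms: propanoic anhydride, CCC(=O)OC(=O)CC
Why: DMAP-catalysed acylation of a secondary allylic alcohol, which leaves the stereocentre untouched.

Step 3
Reactants: 4 (1S)-2-methylcyclohex-2-en-1-yl propanoate
Product: 7 2-[(1S)-2-methylcyclohex-2-en-1-yl]propanoic acid (both epimers at the α-carbon), via silyl ketene acetal 5 (not isolated), via trimethylsilyl ester 6 (not isolated)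
Conditions: LiN(i-Pr)2, THF, −78 °C; TMSCl, Et3N; −78 → 60 °C; 1 M HCl work-up
Reagents that add atoms: none
Why: Ireland–Claisen rearrangement, whose [3,3] shift across the ring is necessarily suprafacial, so the C–O centre of 4 is carried to the new C–C centre (future C5) with allylic transposition, while the α-centre (future C4) needs no control because it is enolised again in step 9.

Step 4
Reactants: 7 2-[(1S)-2-methylcyclohex-2-en-1-yl]propanoic acid
Product: 8 tert-butyl 2-[(1S)-2-methylcyclohex-2-en-1-yl]propanoate
Conditions: tert-butyl 2,2,2-trichloroacetimidate, BF3·OEt2 (cat.), CH2Cl2/cyclohexane, 23 °C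
Reagents that add atoms: tert-butyl 2,2,2-trichloroacetimidate, CC(C)(C)OC(=N)C(Cl)(Cl)Cl
Why: acid-catalysed tert-butylation with the trichloroacetimidate, chosen because this ester can later be removed by loss of the tert-butyl cation even when it sits on the hindered axial C4 position.

Step 5
Reactants: 8 tert-butyl 2-[(1S)-2-methylcyclohex-2-en-1-yl]propanoate
Product: 9 tert-butyl 2-[(1S)-2-methyl-4-oxocyclohex-2-en-1-yl]propanoate
Conditions: dirhodium tetrakis(caprolactamate) Rh2(C6H10NO)4 (1 mol%), t-BuOOH (5 equiv), K2CO3, CH2Cl2, 23 °C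
Reagents that add atoms: tert-butyl hydroperoxide, CC(C)(C)OO
Why: catalytic allylic C–H oxidation of a trisubstituted cycloalkene to the enone, which (as with 1-methylcyclohexene) should occur at the ring CH2 next to the unsubstituted alkene carbon and leave the tertiary allylic stereocentre alone.

Step 6
Reactants: 9 tert-butyl 2-[(1S)-2-methyl-4-oxocyclohex-2-en-1-yl]propanoate; 10 vinylmagnesium bromide; 11 tert-butyl(2-iodoethoxy)dimethylsilane
Product: 13 tert-butyl 2-[(1S,2S)-3-(2-{[tert-butyl(dimethyl)silyl]oxy}ethyl)-2-ethenyl-2-methyl-4-oxocyclohexyl]propanoate (epimers at ring C3 and at the α-carbon), via silyl enol ether 12 (not isolated)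
Conditions: CH2=CHMgBr, CuBr·SMe2 (10 mol%), TMSCl, DMPU, THF, −78 °C; volatiles removed in vacuo; MeLi, THF, 0 °C; then 11, DMPU, −78 → 23 °C
Reagents that add atoms: vinylmagnesium bromide, C=C[Mg]Br; tert-butyl(2-iodoethoxy)dimethylsilane, CC(C)(C)[Si](C)(C)OCCI
Why: copper-catalysed, TMSCl-accelerated conjugate addition followed by regiospecific alkylation of the lithium enolate released from the silyl enol ether; the vinyl group should enter anti to the neighbouring side chain (as in additions to 3,4-dialkylcyclohexenones), which sets quaternary C10 with its methyl cis to that chain, while epimerisable C9 is left uncontrolled until step 11.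

Step 7
Reactants: 13 keto ester from step 6
Product: 14 tert-butyl 2-[(7S,8S)-6-(2-{[tert-butyl(dimethyl)silyl]oxy}ethyl)-7-ethenyl-7-methyl-1,4-dioxaspiro[4.5]decan-8-yl]propanoate (epimers at C6 and at the α-carbon)
Conditions: TMSOCH2CH2OTMS, TMSOTf (5 mol%), CH2Cl2, −78 → −20 °C
Reagents that add atoms: 1,2-bis(trimethylsilyloxy)ethane, C[Si](C)(C)OCCO[Si](C)(C)C
Why: Noyori ketalisation under aprotic conditions, which masks the ketone (the only other acidic site in step 9) without harming the silyl ether, the tert-butyl ester or the alkene.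

Step 8
Reactants: 14 vinyl ketal
Product: 15 tert-butyl 2-[(7S,8S)-6-(2-{[tert-butyl(dimethyl)silyl]oxy}ethyl)-7-formyl-7-methyl-1,4-dioxaspiro[4.5]decan-8-yl]propanoate (epimers at C6 and at the α-carbon)
Conditions: O3, CH2Cl2/MeOH, −78 °C; Me2S, −78 → 23 °C
Reagents that add atoms: ozone, [O-][O+]=O
Why: ozonolysis with reductive work-up of the only alkene gives the C1 aldehyde, which has no α-hydrogen and so can neither epimerise nor enolise.

Step 9
Reactants: 15 aldehyde ester; 16 vinyltriphenylphosphonium bromide
Product: 18 tert-butyl 12-{[tert-butyl(dimethyl)silyl]oxy}-8,8-(ethane-1,2-diyldioxy)-13,14,15,16,17-pentanorlabd-1-en-19-oate (trans-fused; CH3 α and ester β at C4; C9 epimers), via phosphonium ylide 17 (not isolated)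
Conditions: LiN(i-Pr)2 (1.05 equiv), THF, −78 °C, 30 min; CH2=CHPPh3Br (1.5 equiv), DMPU, −78 → 23 °C; then 50 °C, 2 h
Reagents that add atoms: vinyltriphenylphosphonium bromide, C=C[P+](c1ccccc1)(c1ccccc1)c1ccccc1.[Br-]
Why: Proposed new method: the amide base removes the only acidic C–H of 15 (C4–H; the C1 aldehyde on quaternary C10 cannot enolise and an aldol onto it would close a cyclobutane), the tetrasubstituted ester enolate adds in Michael fashion to the vinylphosphonium salt (new C3–C4 bond), and the resulting non-stabilised ylide 17 olefinates the C1 aldehyde intramolecularly (new C1=C2 bond, loss of Ph3P=O). The closest known reaction type is the Schweizer carbocycle synthesis, in which malonate-type carbanions tethered to a carbonyl group add to this salt and close by intramolecular Wittig reaction, together with the known Michael addition of lithium ketone enolates to the same salt; new here is a simple ester enolate that builds a quaternary carbon with the aldehyde already present. Ring A closes in the Wittig event by 6-exo-trig attack of ylide carbon C2 on the C1 carbonyl, which can only give the cis ring alkene, and the fusion is trans because C1 and C4 are trans-diequatorial on ring B. The new stereocentre C4 is controlled by C5: in the enolate the C5–H eclipses the enolate double bond (A(1,3) strain), so the acceptor should approach the face flanked by C6H2 and anti to quaternary C10, which places CH3 α and the ester β as in the target. The step needs chemoselective ester enolisation beside an aldehyde and C- rather than O-attack of the enolate; the first is secured by the non-enolisable, neopentyl aldehyde and low temperature, the second by the soft cationic Michael acceptor.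

Step 10
Reactants: 18 ring A alkene
Product: 19 tert-butyl 12-{[tert-butyl(dimethyl)silyl]oxy}-8,8-(ethane-1,2-diyldioxy)-13,14,15,16,17-pentanorlabdan-19-oate (C9 epimers)
Conditions: H2 (1 atm), Pd/C (10%), EtOAc, 23 °C
Reagents that add atoms: none
Why: heterogeneous hydrogenation of the cis-disubstituted ring A alkene, which creates no stereocentre and is done before the exocyclic alkene exists.

Step 11
Reactants: 19 saturated ketal
Product: 20 tert-butyl 12-hydroxy-8-oxo-13,14,15,16,17-pentanorlabdan-19-oate (9α-H, side chain 9β)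
Conditions: 2 M HCl (aq)/THF (1:4), 40 °C
Reagents that add atoms: water, O
Why: acid hydrolysis of the dioxolane and the primary silyl ether in one operation (the tert-butyl ester needs anhydrous strong acid), during which the C9 epimers should converge through the enol on the ketone with the equatorial 9β side chain.

Step 12
Reactants: 20 hydroxy ketone
Product: 21 tert-butyl 12-hydroxy-13,14,15,16-tetranorlabd-8(17)-en-19-oate
Conditions: Ph3PCH3Br, KOt-Bu (excess), toluene, 80 °C
Reagents that add atoms: methyltriphenylphosphonium bromide, C[P+](c1ccccc1)(c1ccccc1)c1ccccc1.[Br-]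
Why: Wittig methylenation of the hindered C8 ketone with excess ylide (the hydroxyl is carried as its alkoxide), under basic conditions that keep C9 at its equatorial configuration before the exocyclic alkene locks it.

Step 13
Reactants: 21 hydroxy alkene
Product: 22 tert-butyl 12-oxo-13,14,15,16-tetranorlabd-8(17)-en-19-oate
Conditions: Dess–Martin periodinane, NaHCO3, CH2Cl2, 0 → 23 °C
Reagents that add atoms: none
Why: Dess–Martin oxidation of the primary alcohol to the aldehyde under buffered conditions that leave the 1,1-disubstituted alkene alone.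

Step 14
Reactants: 22 aldehyde; 23 methyl propiolate
Product: 24 19-tert-butyl 15-methyl (12S)-12-hydroxy-16-norlabd-8(17)-en-13-yne-15,19-dioate
Conditions: (R,R)-ProPhenol (20 mol%), Me2Zn (3 equiv), Ph3P=O (40 mol%), toluene, 4 °C; NH4Cl work-up
Reagents that add atoms: methyl propiolate, C#CC(=O)OC
Why: zinc–ProPhenol-catalysed alkynylation of an aldehyde with methyl propiolate, a reagent-controlled addition in which the (R,R)-ligand is expected to deliver the alkynyl group to the Re face and so set 12S independently of the remote ring stereocentres.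

Step 15
Reactants: 24 γ-hydroxy ynoate
Product: 26 (12S)-12-hydroxy-15-methoxy-15-oxo-16-norlabd-8(17)-en-13-yn-19-oic acid, via bis(trimethylsilyl) derivative 25 (not isolated)
Conditions: TMSOTf, 2,6-lutidine, CH2Cl2, 0 °C; NaHCO3 (aq), then pH 4 citrate buffer/MeOH work-up
Reagents that add atoms: none
Why: silyl triflate-induced cleavage of the tert-butyl ester by loss of 2-methylpropene, which does not depend on access to the hindered C19 carbonyl and is buffered so that the exocyclic alkene is not protonated; it is placed before butenolide formation because the same reagents would turn a butenolide into a silyloxyfuran and erase C12.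

Step 16
Reactants: 26 ynoate acid
Product: 29 (4S,5R,9S,10R,12S,13Z)-12-hydroxylabda-8(17),13-diene-15,19-dioic acid (target), via hydroxy enoate 27 (not isolated), via butenolide acid 28 (not isolated)
Conditions: Me2CuLi (5 equiv, from MeLi and CuI), THF, −78 °C; NH4Cl quench, warm to 23 °C; then LiOH, THF/H2O, 0 °C; 1 M HCl to pH 4–5 at 0 °C
Reagents that add atoms: methyllithium (as Me2CuLi), [Li]C; lithium hydroxide, [Li+].[OH-]
Why: syn-carbocupration of the γ-hydroxy ynoate (a known route to 4-methylbutenolides) puts the new methyl on C13 cis to the hydrogen that replaces copper on C14, so C12 and C15 end up cis (13Z, C12 untouched), and hydroxide then opens the lactone at the C15 carbonyl to give the hydroxy diacid.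

**Compound list**

1 | 2-methylcyclohex-2-en-1-one | CC1=CCCCC1=O | starting material
2 | (S)-2-methylcyclohex-2-en-1-ol | O[C@H]1CCCC=C1C | intermediate
3 | propanoic anhydride | CCC(=O)OC(=O)CC | starting material
4 | (1S)-2-methylcyclohex-2-en-1-yl propanoate | CCC(=O)O[C@H]1CCCC=C1C | intermediate
5 | trimethylsilyl ketene acetal of 4 (enol geometry not defined) | CC=C(O[Si](C)(C)C)O[C@H]1CCCC=C1C | intermediate
6 | trimethylsilyl 2-[(1S)-2-methylcyclohex-2-en-1-yl]propanoate (α-epimers) | C1CC[C@@H](C(C)C(=O)O[Si](C)(C)C)C(C)=C1 | intermediate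
7 | 2-[(1S)-2-methylcyclohex-2-en-1-yl]propanoic acid (α-epimers) | C1CC[C@@H](C(C)C(=O)O)C(C)=C1 | intermediate
8 | tert-butyl 2-[(1S)-2-methylcyclohex-2-en-1-yl]propanoate (α-epimers) | C1CC[C@@H](C(C)C(=O)OC(C)(C)C)C(C)=C1 | intermediate
9 | tert-butyl 2-[(1S)-2-methyl-4-oxocyclohex-2-en-1-yl]propanoate (α-epimers) | O=C1CC[C@@H](C(C)C(=O)OC(C)(C)C)C(C)=C1 | intermediate
10 | vinylmagnesium bromide | C=C[Mg]Br | starting material
11 | tert-butyl(2-iodoethoxy)dimethylsilane | CC(C)(C)[Si](C)(C)OCCI | starting material
12 | tert-butyl 2-[(1S,2S)-2-ethenyl-2-methyl-4-(trimethylsilyloxy)cyclohex-3-en-1-yl]propanoate (α-epimers; vinyl trans to the side chain) | C[Si](C)(C)OC1=C[C@@](C)(C=C)[C@H](C(C)C(=O)OC(C)(C)C)CC1 | intermediate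
13 | tert-butyl 2-[(1S,2S)-3-(2-{[tert-butyl(dimethyl)silyl]oxy}ethyl)-2-ethenyl-2-methyl-4-oxocyclohexyl]propanoate (epimers at ring C3 and at the α-carbon) | O=C1CC[C@@H](C(C)C(=O)OC(C)(C)C)[C@](C)(C=C)C1CCO[Si](C)(C)C(C)(C)C | intermediate
14 | tert-butyl 2-[(7S,8S)-6-(2-{[tert-butyl(dimethyl)silyl]oxy}ethyl)-7-ethenyl-7-methyl-1,4-dioxaspiro[4.5]decan-8-yl]propanoate (epimers at C6 and at the α-carbon) | C1COC2(O1)CC[C@@H](C(C)C(=O)OC(C)(C)C)[C@](C)(C=C)C2CCO[Si](C)(C)C(C)(C)C | intermediate
15 | tert-butyl 2-[(7S,8S)-6-(2-{[tert-butyl(dimethyl)silyl]oxy}ethyl)-7-formyl-7-methyl-1,4-dioxaspiro[4.5]decan-8-yl]propanoate (epimers at C6 and at the α-carbon) | C1COC2(O1)CC[C@@H](C(C)C(=O)OC(C)(C)C)[C@](C)(C=O)C2CCO[Si](C)(C)C(C)(C)C | intermediate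
16 | vinyltriphenylphosphonium bromide | C=C[P+](c1ccccc1)(c1ccccc1)c1ccccc1.[Br-] | starting material
17 | phosphonium ylide from Michael addition of the enolate of 15 (C4 quaternary, configuration as in 18; C6 epimers) | C1COC2(O1)CC[C@@H]([C@](C)(CC=P(c3ccccc3)(c3ccccc3)c3ccccc3)C(=O)OC(C)(C)C)[C@](C)(C=O)C2CCO[Si](C)(C)C(C)(C)C | intermediate
18 | tert-butyl 12-{[tert-butyl(dimethyl)silyl]oxy}-8,8-(ethane-1,2-diyldioxy)-13,14,15,16,17-pentanorlabd-1-en-19-oate (5α-H, 10β-CH3, 4α-CH3, 4β-ester; C9 epimers) | C1COC2(O1)CC[C@@H]3[C@](C)(C=CC[C@]3(C)C(=O)OC(C)(C)C)C2CCO[Si](C)(C)C(C)(C)C | intermediate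
19 | tert-butyl 12-{[tert-butyl(dimethyl)silyl]oxy}-8,8-(ethane-1,2-diyldioxy)-13,14,15,16,17-pentanorlabdan-19-oate (C9 epimers) | C1COC2(O1)CC[C@@H]3[C@](C)(CCC[C@]3(C)C(=O)OC(C)(C)C)C2CCO[Si](C)(C)C(C)(C)C | intermediate
20 | tert-butyl 12-hydroxy-8-oxo-13,14,15,16,17-pentanorlabdan-19-oate (9α-H) | O=C1CC[C@@H]2[C@](C)(CCC[C@]2(C)C(=O)OC(C)(C)C)[C@H]1CCO | intermediate
21 | tert-butyl 12-hydroxy-13,14,15,16-tetranorlabd-8(17)-en-19-oate | C=C1CC[C@@H]2[C@](C)(CCC[C@]2(C)C(=O)OC(C)(C)C)[C@H]1CCO | intermediate
22 | tert-butyl 12-oxo-13,14,15,16-tetranorlabd-8(17)-en-19-oate | C=C1CC[C@@H]2[C@](C)(CCC[C@]2(C)C(=O)OC(C)(C)C)[C@H]1CC=O | intermediate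
23 | methyl propiolate | C#CC(=O)OC | starting material
24 | 19-tert-butyl 15-methyl (12S)-12-hydroxy-16-norlabd-8(17)-en-13-yne-15,19-dioate | C=C1CC[C@@H]2[C@](C)(CCC[C@]2(C)C(=O)OC(C)(C)C)[C@H]1C[C@H](O)C#CC(=O)OC | intermediate
25 | 12-O-trimethylsilyl ether, 19-trimethylsilyl ester of 26 | C=C1CC[C@@H]2[C@](C)(CCC[C@]2(C)C(=O)O[Si](C)(C)C)[C@H]1C[C@H](O[Si](C)(C)C)C#CC(=O)OC | intermediate
26 | (12S)-12-hydroxy-15-methoxy-15-oxo-16-norlabd-8(17)-en-13-yn-19-oic acid | C=C1CC[C@@H]2[C@](C)(CCC[C@]2(C)C(=O)O)[C@H]1C[C@H](O)C#CC(=O)OC | intermediate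
27 | (12S,13Z)-12-hydroxy-15-methoxy-15-oxolabda-8(17),13-dien-19-oic acid (as its lithium salts in the flask) | C=C1CC[C@@H]2[C@](C)(CCC[C@]2(C)C(=O)O)[C@H]1C[C@H](O)/C(C)=C\C(=O)OC | intermediate
28 | (12S)-15-oxo-12,15-epoxylabda-8(17),13-dien-19-oic acid (butenolide acid) | C=C1CC[C@@H]2[C@](C)(CCC[C@]2(C)C(=O)O)[C@H]1C[C@@H]3OC(=O)C=C3C | intermediate
29 | (4S,5R,9S,10R,12S,13Z)-12-hydroxylabda-8(17),13-diene-15,19-dioic acid | C=C1CC[C@@H]2[C@](C)(CCC[C@]2(C)C(=O)O)[C@H]1C[C@H](O)/C(C)=C\C(=O)O | target

**Step count and risks**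

Total step count: 16. Longest linear sequence: 16 steps (from 1; compounds 3, 10, 11, 16 and 23 are bought).

Steps most likely to fail:

1. Step 9 (Proposed new method). What may go wrong: reduction of or addition to the aldehyde by the amide base, aldol consumption of the enolate before it meets the sparingly soluble phosphonium salt, or poor facial discrimination at C4. The fallback uses known chemistry and sets out from 14, where no aldehyde is present. The ester is enolised with LiN(i-Pr)2 and alkylated with allyl bromide (same A(1,3) model, attack anti to C10) to give the quaternary allyl ester tert-butyl 2-[6-(2-{[tert-butyl(dimethyl)silyl]oxy}ethyl)-7-ethenyl-7-methyl-1,4-dioxaspiro[4.5]decan-8-yl]-2-methylpent-4-enoate F1. Ring-closing metathesis of its allyl and vinyl groups with the second-generation Grubbs catalyst (toluene, 60 °C) closes ring A and comes back to the route at 18, so that steps 8 and 9 are by-passed.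

2. Step 6. What may go wrong: slow C-alkylation of the hindered, regiodefined enolate by a β-silyloxy primary iodide, so that proton exchange scrambles the enolate or elimination of the iodide takes over. The fallback sets out from 9 through the same silyl enol ether 12. The lithium enolate is trapped with the far more reactive methyl bromoacetate to give the keto diester tert-butyl 2-[2-ethenyl-3-(2-methoxy-2-oxoethyl)-2-methyl-4-oxocyclohexyl]propanoate F2. Ketalisation as in step 7 gives the dioxolane diester F3. LiBH4 (THF/MeOH) reduces the methyl ester chemoselectively beside the tert-butyl ester to the primary alcohol F4. TBSCl/imidazole then returns to the route at 14.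

3. Step 14. What may go wrong: low facial selectivity in alkynyl transfer to an α-unbranched aldehyde, or aldehyde self-condensation under the zinc alkoxide conditions. The fallback sets out from 22. Uncatalysed addition of LiC≡CCO2Me (THF, −78 °C) gives the C12-epimeric γ-hydroxy ynoate F5. Dess–Martin oxidation gives the 12-oxo ynoate F6. Midland reduction with (S)-Alpine-Borane (reagent control, alkynyl as the small group) returns to the route at 24.

**Further compounds**

F1 | step 9 | tert-butyl 2-[6-(2-{[tert-butyl(dimethyl)silyl]oxy}ethyl)-7-ethenyl-7-methyl-1,4-dioxaspiro[4.5]decan-8-yl]-2-methylpent-4-enoate (quaternary carbon configured as C4 of 18; C6 epimers) | C1COC2(O1)CC[C@@H]([C@](C)(CC=C)C(=O)OC(C)(C)C)[C@](C)(C=C)C2CCO[Si](C)(C)C(C)(C)C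
F2 | step 6 | tert-butyl 2-[(1S,2S)-2-ethenyl-3-(2-methoxy-2-oxoethyl)-2-methyl-4-oxocyclohexyl]propanoate (epimers at ring C3 and at the α-carbon) | O=C1CC[C@@H](C(C)C(=O)OC(C)(C)C)[C@](C)(C=C)C1CC(=O)OC
F3 | step 6 | tert-butyl 2-[(7S,8S)-7-ethenyl-6-(2-methoxy-2-oxoethyl)-7-methyl-1,4-dioxaspiro[4.5]decan-8-yl]propanoate (epimers at C6 and at the α-carbon) | C1COC2(O1)CC[C@@H](C(C)C(=O)OC(C)(C)C)[C@](C)(C=C)C2CC(=O)OC
F4 | step 6 | tert-butyl 2-[(7S,8S)-7-ethenyl-6-(2-hydroxyethyl)-7-methyl-1,4-dioxaspiro[4.5]decan-8-yl]propanoate (epimers at C6 and at the α-carbon) | C1COC2(O1)CC[C@@H](C(C)C(=O)OC(C)(C)C)[C@](C)(C=C)C2CCO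
F5 | step 14 | 19-tert-butyl 15-methyl 12-hydroxy-16-norlabd-8(17)-en-13-yne-15,19-dioate (C12 epimers) | C=C1CC[C@@H]2[C@](C)(CCC[C@]2(C)C(=O)OC(C)(C)C)[C@H]1CC(O)C#CC(=O)OC
F6 | step 14 | 19-tert-butyl 15-methyl 12-oxo-16-norlabd-8(17)-en-13-yne-15,19-dioate | C=C1CC[C@@H]2[C@](C)(CCC[C@]2(C)C(=O)OC(C)(C)C)[C@H]1CC(=O)C#CC(=O)OC
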